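Everything rests on the C5–C10 bond of ring A. In ring A the fully substituted spiro carbon C10 is bonded to C5, and C5 carries the formyl carbon C6; C10 is therefore taken from a malonate (its ester carbons become C20 and C9) and C5=C6 from a tethered nitroalkene. A chiral amine–thiourea closes ring A by intramolecular Michael addition and sets C5 in the same operation; lactonisation from C6 later fixes C10. The precursor, a (2Z,5E)-4,4-dimethyl-6-nitrohexa-2,5-dienyl malonate, is unveiled last by neutral dehydration so that no achiral base can cyclise it. A Diels–Alder reaction and a vinyl-radical closure then build rings C and D.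

Key step: step 11

Numbering: skeletal atoms carry the kaurane numbers C1–C20 (ring A: C1–C5 and C10; lactone: C10, C20, O, C7, C8, C9; ring C: C8, C9, C11–C14; ring D: C8, C14, C13, C16, C15).
Assumption: the sense of induction of the thiourea catalyst in this intramolecular case is not assigned in advance; the enantiomer used is taken to be the one that delivers the R configuration at C5.

Step 1
Reactants: 1 2,2-dimethylpropane-1,3-diol
Product: 2 3-{[tert-butyl(dimethyl)silyl]oxy}-2,2-dimethylpropan-1-ol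
Conditions: NaH (1.0 equiv), THF, 0 °C to rt; TBSCl (1.0 equiv)
Reagents that add atoms: tert-butyl(chloro)dimethylsilane (TBSCl), CC(C)(C)[Si](C)(C)Cl
Why: Monosilylation of a symmetrical diol through its sparingly soluble mono-sodium alkoxide (Williamson-type O-silylation) should stop cleanly at the mono-ether.

Step 2
Reactants: 2 mono-silyl ether
Product: 3 3-{[tert-butyl(dimethyl)silyl]oxy}-2,2-dimethylpropanal
Conditions: (COCl)2, DMSO, CH2Cl2, −78 °C; Et3N, −78 to 0 °C
Reagents that add atoms: none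
Why: Swern oxidation of the neopentyl alcohol gives an aldehyde that cannot enolise or over-oxidise.

Step 3
Reactants: 3 silyloxy aldehyde; 4 methyl 2-[bis(2,2,2-trifluoroethoxy)phosphoryl]acetate
Product: 5 methyl (2Z)-5-{[tert-butyl(dimethyl)silyl]oxy}-4,4-dimethylpent-2-enoate
Conditions: KN(SiMe3)2, 18-crown-6, THF, −78 °C
Reagents that add atoms: none
Why: Still–Gennari olefination (kinetically controlled elimination from the trifluoroethyl phosphonate adduct) should give the Z-enoate, and an α-quaternary aldehyde is a favourable substrate; this sets the C2=C3 geometry.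

Step 4
Reactants: 5 Z-enoate
Product: 6 (2Z)-5-{[tert-butyl(dimethyl)silyl]oxy}-4,4-dimethylpent-2-en-1-ol
Conditions: iBu2AlH (2.2 equiv), CH2Cl2, −78 °C; aq. potassium sodium tartrate
Reagents that add atoms: none
Why: 1,2-Reduction of the enoate with the aluminium hydride gives the allylic alcohol without touching the alkene geometry.

Step 5
Reactants: 6 Z-allylic alcohol
Product: 7 {[(3Z)-5-bromo-2,2-dimethylpent-3-en-1-yl]oxy}(tert-butyl)dimethylsilane
Conditions: CBr4, PPh3, CH2Cl2, 0 °C
Reagents that add atoms: tetrabromomethane, BrC(Br)(Br)Br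
Why: Appel bromination proceeds by SN2 displacement at the primary allylic carbon under neutral conditions, so the Z-alkene should survive.

Step 6
Reactants: 7 Z-allylic bromide; 8 dimethyl malonate
Product: 9 dimethyl 2-[(2Z)-5-{[tert-butyl(dimethyl)silyl]oxy}-4,4-dimethylpent-2-en-1-yl]propanedioate
Conditions: dimethyl malonate (3 equiv), NaH (2 equiv), THF, 0 °C to rt
Reagents that add atoms: none
Why: Malonic ester alkylation by direct SN2 (no metal π-allyl, hence no Z/E scrambling); the SN2′ site is neopentyl and blocked, and excess malonate suppresses dialkylation.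

Step 7
Reactants: 9 silyloxy malonate
Product: 10 dimethyl 2-[(2Z)-5-hydroxy-4,4-dimethylpent-2-en-1-yl]propanedioate
Conditions: HF·pyridine, THF/pyridine, 0 °C to rt
Reagents that add atoms: none
Why: Fluoride-mediated desilylation under buffered conditions leaves the malonate and the Z-alkene untouched.

Step 8
Reactants: 10 hydroxy malonate
Product: 11 dimethyl 2-[(2Z)-4,4-dimethyl-5-oxopent-2-en-1-yl]propanedioate
Conditions: Dess–Martin periodinane, CH2Cl2, 0 °C to rt
Reagents that add atoms: none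
Why: Periodinane oxidation is neutral, so the malonate C–H and the non-enolisable neopentyl aldehyde coexist without aldol closure.

Step 9
Reactants: 11 aldehyde malonate; 12 nitromethane
Product: 13 dimethyl 2-[(2Z,5RS)-5-hydroxy-4,4-dimethyl-6-nitrohex-2-en-1-yl]propanedioate
Conditions: MeNO2 (solvent), 1,1,3,3-tetramethylguanidine (10 mol %), 0 °C; AcOH quench
Reagents that add atoms: none
Why: Henry (nitroaldol) addition in neat nitromethane outcompetes the reversible intramolecular malonate aldol; the carbinol centre is lost in the next step, so its configuration is irrelevant.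

Step 10
Reactants: 13 nitro alcohol
Product: 14 dimethyl 2-[(2Z,5E)-4,4-dimethyl-6-nitrohexa-2,5-dien-1-yl]propanedioate
Conditions: N,N′-dicyclohexylcarbodiimide, CuCl (cat.), Et2O, rt; used at once
Reagents that add atoms: none
Why: Carbodiimide-mediated dehydration of a β-nitro alcohol gives the (E)-nitroalkene without any amine base, so the malonate cannot cyclise in a racemic background reaction.

Step 11
Reactants: 14 nitrodienyl malonate
Product: 15 dimethyl (6R)-5,5-dimethyl-6-(nitromethyl)cyclohex-3-ene-1,1-dicarboxylate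
Conditions: 1-[3,5-bis(trifluoromethyl)phenyl]-3-[trans-2-(dimethylamino)cyclohexyl]thiourea (10 mol %, whichever enantiomer gives (6R)-15), toluene, 0 °C to rt
Reagents that add atoms: none
Why: The tertiary amine of the catalyst deprotonates the malonate C–H while the thiourea hydrogen-bonds the nitro group, the tethered carbanion (C10) adds to the β-carbon C5 of the nitroalkene, and protonation of the nitronate leaves the nitromethyl group (C6). The closest known reaction type is the bifunctional amine–thiourea-catalysed Michael addition of malonates to nitroalkenes in its intramolecular form. Ring A closes in the 6-exo-trig mode. The only new stereocentre, C5, is set by the catalyst, which selects one enantiotopic face of the nitroalkene inside the hydrogen-bonded ion pair; C10 carries two identical esters and stays prochiral. The step needs enantiofacial selectivity and clean C-alkylation at the neopentyl C5, and these are secured by the (2Z)-alkene and the C4 gem-dimethyl group, which fold donor and acceptor into one reactive geometry, by the absence of γ-hydrogens on the nitroalkene, and by the absence of achiral base.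

Step 12
Reactants: 15 nitromethyl diester
Product: 16 dimethyl (6R)-6-formyl-5,5-dimethylcyclohex-3-ene-1,1-dicarboxylate
Conditions: NaOMe (1.05 equiv), MeOH, 0 °C, short; then aq. TiCl3, NH4OAc buffer (pH 5–6), THF, 0 °C; crude used at once
Reagents that add atoms: water, O
Why: Nef reaction in its reductive variant (nitronate, reduction to the imine by TiCl3, hydrolysis) should unveil the C6 aldehyde under near-neutral conditions that spare esters, alkene and the enolisable C5 centre.

Step 13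
Reactants: 16 formyl diester
Product: 18 methyl (3aR,7aS)-4,4-dimethyl-1-oxo-1,3,3a,4,7,7a-hexahydro-2-benzofuran-7a-carboxylate, via hydroxy diester 17 (not isolated)
Conditions: NaBH4, MeOH, −20 °C; then TsOH·H2O (cat.), CH2Cl2, rt
Reagents that add atoms: none
Why: Borohydride reduction then acid-catalysed lactonisation: only the ester cis to C6 can close the cis-fused γ-lactone, so C10 becomes stereogenic with C20 cis to C6 (substrate control) and C5 is no longer α to a carbonyl.

Step 14
Reactants: 18 lactone ester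
Product: 21 (1R,6R)-6-({[tert-butyl(dimethyl)silyl]oxy}methyl)-1-(methoxycarbonyl)-5,5-dimethylcyclohex-3-ene-1-carboxylic acid, via lithium hydroxy carboxylate 19 (not isolated), via bis-silylated compound 20 (not isolated)
Conditions: LiOH (1.05 equiv), THF/H2O, 0 °C; evaporate; TBSCl (2.5 equiv), imidazole, DMF, rt; then AcOH/THF/H2O, rt
Reagents that add atoms: lithium hydroxide, [Li+].[OH-]; tert-butyl(chloro)dimethylsilane (TBSCl), CC(C)(C)[Si](C)(C)Cl
Why: Saponification of the γ-lactone (much faster than the neopentyl methyl ester), silylation of alkoxide and carboxylate, and hydrolysis of the labile silyl ester leave C20 as the free acid, C9 as the ester and C6 protected, which stores the differentiation made in step 13.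

Step 15
Reactants: 21 silyloxy acid ester
Product: 23 methyl (1R,6R)-6-({[tert-butyl(dimethyl)silyl]oxy}methyl)-1-(hydroxymethyl)-5,5-dimethylcyclohex-3-ene-1-carboxylate, via acyl imidazole 22 (not isolated)
Conditions: 1,1′-carbonyldiimidazole, THF, rt to 40 °C; then NaBH4, H2O, 0 °C
Reagents that add atoms: none
Why: Acyl imidazole formation and borohydride reduction convert only the activated C20 carboxyl into the alcohol; the methyl ester survives, and the ring alkene, which borane would hydroborate, is not at risk.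

Step 16
Reactants: 23 hydroxy ester
Product: 24 (1R,6R)-6-({[tert-butyl(dimethyl)silyl]oxy}methyl)-1-(hydroxymethyl)-5,5-dimethylcyclohex-3-ene-1-carbaldehyde
Conditions: iBu2AlH (2.2 equiv), CH2Cl2, −78 °C; aq. potassium sodium tartrate; used at once
Reagents that add atoms: none
Why: Partial ester reduction at low temperature: the neighbouring aluminium alkoxide chelates the tetrahedral intermediate of the hindered ester, so the C9 aldehyde should be released only on work-up.

Step 17
Reactants: 24 hydroxy aldehyde; 25 2,2,6-trimethyl-4H-1,3-dioxin-4-one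
Product: 27 (6R,11R)-4-acetyl-11-({[tert-butyl(dimethyl)silyl]oxy}methyl)-10,10-dimethyl-2-oxaspiro[5.5]undeca-4,8-dien-3-one, via acetoacetate 26 (not isolated)
Conditions: toluene, 110 °C; then piperidine (0.2 equiv), AcOH (0.2 equiv), 4 Å molecular sieves, rt
Reagents that add atoms: none
Why: Acetoacetylation of the C20 alcohol by acetylketene (thermal cycloreversion of the dioxinone) and intramolecular Knoevenagel condensation onto the non-enolisable C9 aldehyde close the six-membered unsaturated lactone, whose ring holds C7 cis to C10 on the C8=C9 bond.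

Step 18
Reactants: 27 spiro acetyl dihydropyranone; 28 buta-1,3-diene
Product: 29 (1R,4′aS,6R,8′aS)-8′a-acetyl-6-({[tert-butyl(dimethyl)silyl]oxy}methyl)-5,5-dimethyl-4′a,5′,8′,8′a-tetrahydrospiro[cyclohex-3-ene-1,4′-isochromen]-1′(3′H)-one
Conditions: ZnCl2 (1.5 equiv), CH2Cl2, buta-1,3-diene (excess), sealed vessel, 0 °C to rt
Reagents that add atoms: none
Why: Lewis acid-promoted Diels–Alder reaction of a doubly activated 2-acyl unsaturated lactone builds ring C with the C12=C13 alkene: suprafacial addition puts H9 and the C8 acyl group cis, and the diene should come over the lactone face next to the C1 methylene, because the other face is covered by the C5 branch with its CH2OTBS group (substrate control of C8 and C9).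

Step 19
Reactants: 29 Diels–Alder adduct
Product: 32 (1R,4′aS,6R,8′aS)-6-({[tert-butyl(dimethyl)silyl]oxy}methyl)-5,5-dimethyl-8′a-(prop-2-enoyl)-4′a,5′,8′,8′a-tetrahydrospiro[cyclohex-3-ene-1,4′-isochromen]-1′(3′H)-one, via Mannich base 30 (not isolated), via ammonium iodide 31 (not isolated)
Conditions: LiN(SiMe3)2, THF, −78 °C; N,N-dimethylmethaniminium iodide, −78 to 0 °C; MeI, THF/MeOH, rt; aq. NaHCO3, rt
Reagents that add atoms: N,N-dimethylmethaniminium iodide (Eschenmoser's salt), C=[N+](C)C.[I-]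
Why: Mannich reaction of the methyl ketone enolate (the only enolisable position), N-methylation and E1cB elimination (α-methylenation) add C17 and give the vinyl ketone.

Step 20
Reactants: 32 vinyl ketone
Product: 33 (1R,4′aS,6R,8′aS)-6-({[tert-butyl(dimethyl)silyl]oxy}methyl)-8′a-(2-iodoprop-2-enoyl)-5,5-dimethyl-4′a,5′,8′,8′a-tetrahydrospiro[cyclohex-3-ene-1,4′-isochromen]-1′(3′H)-one
Conditions: iodine (1.5 equiv), pyridine/CH2Cl2 (1:1), 0 °C to rt
Reagents that add atoms: iodine, II
Why: α-Iodination of an enone by the Baylis–Hillman-type addition–elimination sequence (pyridine adds, the enolate is iodinated, pyridine leaves); only the unhindered vinyl ketone accepts pyridine.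

Step 21
Reactants: 33 α-iodo vinyl ketone
Product: 34 (5R,8S,9S,10R,13R)-6-{[tert-butyl(dimethyl)silyl]oxy}-15-oxo-6,7-secokaura-2,16-dien-7,20-olide
Conditions: Bu3SnH (1.2 equiv, syringe pump), 2,2′-azobis(2-methylpropanenitrile) (0.2 equiv), benzene (5 mM), 80 °C
Reagents that add atoms: none
Why: 5-exo-trig cyclisation of the α-carbonyl vinyl radical onto C13 of the cyclohexene, then hydrogen transfer to C12, closes ring D as the bicyclo[3.2.1]octane with the methylene ketone in place; a σ-vinyl radical prefers exo closure, C13 is fixed by the bridge, and rearrangement would need an unstabilised primary radical.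

Step 22
Reactants: 34 ring D enone
Product: 35 (5R,8S,9S,10R,13R,15R)-6-{[tert-butyl(dimethyl)silyl]oxy}-15-hydroxy-6,7-secokaura-2,16-dien-7,20-olide
Conditions: NaBH4, CeCl3·7H2O, MeOH, −78 °C
Reagents that add atoms: none
Why: Luche 1,2-reduction: hydride should add to the exo face of the C15 carbonyl (the side of the one-carbon bridge C14), so the hydroxyl ends on the face turned to the C9–C11–C12 bridge, as the target requires.

Step 23
Reactants: 35 allylic alcohol
Product: 36 (5R,8S,9S,10R,13R,15S,16S)-6-{[tert-butyl(dimethyl)silyl]oxy}-16,17-epoxy-15-hydroxy-6,7-secokaur-2-en-7,20-olide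
Conditions: VO(acac)2 (5 mol %), tBuOOH (1.5 equiv, in decane), CH2Cl2, 0 °C to rt
Reagents that add atoms: tert-butyl hydroperoxide, CC(C)(C)OO
Why: Hydroxyl-directed vanadium-catalysed epoxidation delivers oxygen to C16=C17 from the face of the C15 hydroxyl (epoxide oxygen cis to OH) and ignores the isolated ring A alkene.

Step 24
Reactants: 36 epoxy alcohol
Product: 37 (5R,8S,9S,10R,13R,15S,16S)-6-{[tert-butyl(dimethyl)silyl]oxy}-16,17-epoxy-15-[(triethylsilyl)oxy]-6,7-secokaur-2-en-7,20-olide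
Conditions: Et3SiOTf, 2,6-lutidine (excess), CH2Cl2, −78 °C
Reagents that add atoms: triethylsilyl trifluoromethanesulfonate, CC[Si](CC)(CC)OS(=O)(=O)C(F)(F)F
Why: Silylation of the hindered secondary alcohol with the silyl triflate under buffered, cold conditions protects it from the chromium oxidant of the next step.

Step 25
Reactants: 37 bis-silyl ether
Product: 38 (5R,8S,9S,10S,13R,15S,16S)-6-{[tert-butyl(dimethyl)silyl]oxy}-16,17-epoxy-1-oxo-15-[(triethylsilyl)oxy]-6,7-secokaur-2-en-7,20-olide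
Conditions: CrO3 (15 equiv), 3,5-dimethylpyrazole (15 equiv), CH2Cl2, −20 °C
Reagents that add atoms: chromium trioxide, O=[Cr](=O)=O
Why: Allylic C–H oxidation with the CrO3–3,5-dimethylpyrazole complex: C1 is the only allylic C–H position (C4 is quaternary), and no other alkene or free alcohol is left in the molecule.

Step 26
Reactants: 38 ring A enone
Product: 39 (5R,8S,9S,10S,13R,15S,16S)-16,17-epoxy-6,15-dihydroxy-1-oxo-6,7-secokaur-2-en-7,20-olide
Conditions: Et3N·3HF, MeCN, rt to 40 °C
Reagents that add atoms: none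
Why: Fluoride-mediated cleavage of both silyl ethers with a nearly neutral fluoride source should spare the epoxy alcohol, the enone and the lactone.

Step 27
Reactants: 39 diol
Product: 40 (5R,8S,9S,10S,13R,15S,16S)-16,17-epoxy-15-hydroxy-1,6-dioxo-6,7-secokaur-2-en-7,20-olide (CNP0537841.1)
Conditions: TEMPO (10 mol %), PhI(OAc)2 (1.2 equiv), CH2Cl2, rt
Reagents that add atoms: none
Why: TEMPO-mediated (oxoammonium) oxidation is selective for the primary C6 alcohol over the hindered secondary C15 alcohol, and the base-free medium should not epimerise C5 next to the new aldehyde.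

Compound list
1 | 2,2-dimethylpropane-1,3-diol | CC(C)(CO)CO | starting material
2 | 3-{[tert-butyl(dimethyl)silyl]oxy}-2,2-dimethylpropan-1-ol | CC(C)(CO)CO[Si](C)(C)C(C)(C)C | intermediate
3 | 3-{[tert-butyl(dimethyl)silyl]oxy}-2,2-dimethylpropanal | CC(C)(C=O)CO[Si](C)(C)C(C)(C)C | intermediate
4 | methyl 2-[bis(2,2,2-trifluoroethoxy)phosphoryl]acetate | COC(=O)CP(=O)(OCC(F)(F)F)OCC(F)(F)F | starting material
5 | methyl (2Z)-5-{[tert-butyl(dimethyl)silyl]oxy}-4,4-dimethylpent-2-enoate | COC(=O)/C=C\C(C)(C)CO[Si](C)(C)C(C)(C)C | intermediate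
6 | (2Z)-5-{[tert-butyl(dimethyl)silyl]oxy}-4,4-dimethylpent-2-en-1-ol | OC/C=C\C(C)(C)CO[Si](C)(C)C(C)(C)C | intermediate
7 | {[(3Z)-5-bromo-2,2-dimethylpent-3-en-1-yl]oxy}(tert-butyl)dimethylsilane | BrC/C=C\C(C)(C)CO[Si](C)(C)C(C)(C)C | intermediate
8 | dimethyl propanedioate (dimethyl malonate) | COC(=O)CC(=O)OC | starting material
9 | dimethyl 2-[(2Z)-5-{[tert-butyl(dimethyl)silyl]oxy}-4,4-dimethylpent-2-en-1-yl]propanedioate | COC(=O)C(C(=O)OC)C/C=C\C(C)(C)CO[Si](C)(C)C(C)(C)C | intermediate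
10 | dimethyl 2-[(2Z)-5-hydroxy-4,4-dimethylpent-2-en-1-yl]propanedioate | COC(=O)C(C(=O)OC)C/C=C\C(C)(C)CO | intermediate
11 | dimethyl 2-[(2Z)-4,4-dimethyl-5-oxopent-2-en-1-yl]propanedioate | COC(=O)C(C(=O)OC)C/C=C\C(C)(C)C=O | intermediate
12 | nitromethane | C[N+](=O)[O-] | starting material
13 | dimethyl 2-[(2Z,5RS)-5-hydroxy-4,4-dimethyl-6-nitrohex-2-en-1-yl]propanedioate | COC(=O)C(C(=O)OC)C/C=C\C(C)(C)C(O)C[N+](=O)[O-] | intermediate
14 | dimethyl 2-[(2Z,5E)-4,4-dimethyl-6-nitrohexa-2,5-dien-1-yl]propanedioate | COC(=O)C(C(=O)OC)C/C=C\C(C)(C)/C=C/[N+](=O)[O-] | intermediate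
15 | dimethyl (6R)-5,5-dimethyl-6-(nitromethyl)cyclohex-3-ene-1,1-dicarboxylate | CC1(C)C=CCC(C(=O)OC)(C(=O)OC)[C@@H]1C[N+](=O)[O-] | intermediate
16 | dimethyl (6R)-6-formyl-5,5-dimethylcyclohex-3-ene-1,1-dicarboxylate | CC1(C)C=CCC(C(=O)OC)(C(=O)OC)[C@@H]1C=O | intermediate
17 | dimethyl (6R)-6-(hydroxymethyl)-5,5-dimethylcyclohex-3-ene-1,1-dicarboxylate | CC1(C)C=CCC(C(=O)OC)(C(=O)OC)[C@@H]1CO | intermediate
18 | methyl (3aR,7aS)-4,4-dimethyl-1-oxo-1,3,3a,4,7,7a-hexahydro-2-benzofuran-7a-carboxylate | CC1(C)C=CC[C@]2(C(=O)OC)C(=O)OC[C@H]12 | intermediate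
19 | lithium (1R,6R)-6-(hydroxymethyl)-1-(methoxycarbonyl)-5,5-dimethylcyclohex-3-ene-1-carboxylate | CC1(C)C=CC[C@@](C(=O)[O-])(C(=O)OC)[C@@H]1CO.[Li+] | intermediate
20 | 1-[tert-butyl(dimethyl)silyl] 1-methyl (1S,6R)-6-({[tert-butyl(dimethyl)silyl]oxy}methyl)-5,5-dimethylcyclohex-3-ene-1,1-dicarboxylate | CC1(C)C=CC[C@@](C(=O)O[Si](C)(C)C(C)(C)C)(C(=O)OC)[C@@H]1CO[Si](C)(C)C(C)(C)C | intermediate
21 | (1R,6R)-6-({[tert-butyl(dimethyl)silyl]oxy}methyl)-1-(methoxycarbonyl)-5,5-dimethylcyclohex-3-ene-1-carboxylic acid | CC1(C)C=CC[C@@](C(=O)O)(C(=O)OC)[C@@H]1CO[Si](C)(C)C(C)(C)C | intermediate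
22 | methyl (1R,6R)-6-({[tert-butyl(dimethyl)silyl]oxy}methyl)-1-(1H-imidazole-1-carbonyl)-5,5-dimethylcyclohex-3-ene-1-carboxylate | CC1(C)C=CC[C@@](C(=O)n2ccnc2)(C(=O)OC)[C@@H]1CO[Si](C)(C)C(C)(C)C | intermediate
23 | methyl (1R,6R)-6-({[tert-butyl(dimethyl)silyl]oxy}methyl)-1-(hydroxymethyl)-5,5-dimethylcyclohex-3-ene-1-carboxylate | CC1(C)C=CC[C@@](CO)(C(=O)OC)[C@@H]1CO[Si](C)(C)C(C)(C)C | intermediate
24 | (1R,6R)-6-({[tert-butyl(dimethyl)silyl]oxy}methyl)-1-(hydroxymethyl)-5,5-dimethylcyclohex-3-ene-1-carbaldehyde | CC1(C)C=CC[C@@](CO)(C=O)[C@@H]1CO[Si](C)(C)C(C)(C)C | intermediate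
25 | 2,2,6-trimethyl-4H-1,3-dioxin-4-one | CC1=CC(=O)OC(C)(C)O1 | starting material
26 | [(1R,6R)-6-({[tert-butyl(dimethyl)silyl]oxy}methyl)-1-formyl-5,5-dimethylcyclohex-3-en-1-yl]methyl 3-oxobutanoate | CC1(C)C=CC[C@@](COC(=O)CC(C)=O)(C=O)[C@@H]1CO[Si](C)(C)C(C)(C)C | intermediate
27 | (6R,11R)-4-acetyl-11-({[tert-butyl(dimethyl)silyl]oxy}methyl)-10,10-dimethyl-2-oxaspiro[5.5]undeca-4,8-dien-3-one | CC1(C)C=CC[C@]2(COC(=O)C(C(C)=O)=C2)[C@@H]1CO[Si](C)(C)C(C)(C)C | intermediate
28 | buta-1,3-diene | C=CC=C | starting material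
29 | (1R,4′aS,6R,8′aS)-8′a-acetyl-6-({[tert-butyl(dimethyl)silyl]oxy}methyl)-5,5-dimethyl-4′a,5′,8′,8′a-tetrahydrospiro[cyclohex-3-ene-1,4′-isochromen]-1′(3′H)-one | CC1(C)C=CC[C@]2(COC(=O)[C@@]3(C(C)=O)CC=CC[C@@H]23)[C@@H]1CO[Si](C)(C)C(C)(C)C | intermediate
30 | (1R,4′aS,6R,8′aS)-6-({[tert-butyl(dimethyl)silyl]oxy}methyl)-8′a-[3-(dimethylamino)propanoyl]-5,5-dimethyl-4′a,5′,8′,8′a-tetrahydrospiro[cyclohex-3-ene-1,4′-isochromen]-1′(3′H)-one | CC1(C)C=CC[C@]2(COC(=O)[C@@]3(C(=O)CCN(C)C)CC=CC[C@@H]23)[C@@H]1CO[Si](C)(C)C(C)(C)C | intermediate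
31 | N,N,N-trimethyl-3-oxo-3-[(1R,4′aS,6R,8′aS)-6-({[tert-butyl(dimethyl)silyl]oxy}methyl)-5,5-dimethyl-1′-oxo-4′a,5′-dihydrospiro[cyclohex-3-ene-1,4′-isochromen]-8′a(1′H,3′H,8′H)-yl]propan-1-aminium iodide | CC1(C)C=CC[C@]2(COC(=O)[C@@]3(C(=O)CC[N+](C)(C)C)CC=CC[C@@H]23)[C@@H]1CO[Si](C)(C)C(C)(C)C.[I-] | intermediate
32 | (1R,4′aS,6R,8′aS)-6-({[tert-butyl(dimethyl)silyl]oxy}methyl)-5,5-dimethyl-8′a-(prop-2-enoyl)-4′a,5′,8′,8′a-tetrahydrospiro[cyclohex-3-ene-1,4′-isochromen]-1′(3′H)-one | CC1(C)C=CC[C@]2(COC(=O)[C@@]3(C(=O)C=C)CC=CC[C@@H]23)[C@@H]1CO[Si](C)(C)C(C)(C)C | intermediate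
33 | (1R,4′aS,6R,8′aS)-6-({[tert-butyl(dimethyl)silyl]oxy}methyl)-8′a-(2-iodoprop-2-enoyl)-5,5-dimethyl-4′a,5′,8′,8′a-tetrahydrospiro[cyclohex-3-ene-1,4′-isochromen]-1′(3′H)-one | CC1(C)C=CC[C@]2(COC(=O)[C@@]3(C(=O)C(I)=C)CC=CC[C@@H]23)[C@@H]1CO[Si](C)(C)C(C)(C)C | intermediate
34 | (5R,8S,9S,10R,13R)-6-{[tert-butyl(dimethyl)silyl]oxy}-15-oxo-6,7-secokaura-2,16-dien-7,20-olide | CC1(C)C=CC[C@]2(COC(=O)[C@@]34C[C@@H](CC[C@@H]23)C(=C)C4=O)[C@@H]1CO[Si](C)(C)C(C)(C)C | intermediate
35 | (5R,8S,9S,10R,13R,15R)-6-{[tert-butyl(dimethyl)silyl]oxy}-15-hydroxy-6,7-secokaura-2,16-dien-7,20-olide | CC1(C)C=CC[C@]2(COC(=O)[C@@]34C[C@@H](CC[C@@H]23)C(=C)[C@H]4O)[C@@H]1CO[Si](C)(C)C(C)(C)C | intermediate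
36 | (5R,8S,9S,10R,13R,15S,16S)-6-{[tert-butyl(dimethyl)silyl]oxy}-16,17-epoxy-15-hydroxy-6,7-secokaur-2-en-7,20-olide | CC1(C)C=CC[C@]2(COC(=O)[C@@]34C[C@@H](CC[C@@H]23)[C@]2(CO2)[C@H]4O)[C@@H]1CO[Si](C)(C)C(C)(C)C | intermediate
37 | (5R,8S,9S,10R,13R,15S,16S)-6-{[tert-butyl(dimethyl)silyl]oxy}-16,17-epoxy-15-[(triethylsilyl)oxy]-6,7-secokaur-2-en-7,20-olide | CC1(C)C=CC[C@]2(COC(=O)[C@@]34C[C@@H](CC[C@@H]23)[C@]2(CO2)[C@H]4O[Si](CC)(CC)CC)[C@@H]1CO[Si](C)(C)C(C)(C)C | intermediate
38 | (5R,8S,9S,10S,13R,15S,16S)-6-{[tert-butyl(dimethyl)silyl]oxy}-16,17-epoxy-1-oxo-15-[(triethylsilyl)oxy]-6,7-secokaur-2-en-7,20-olide | CC1(C)C=CC(=O)[C@]2(COC(=O)[C@@]34C[C@@H](CC[C@@H]23)[C@]2(CO2)[C@H]4O[Si](CC)(CC)CC)[C@@H]1CO[Si](C)(C)C(C)(C)C | intermediate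
39 | (5R,8S,9S,10S,13R,15S,16S)-16,17-epoxy-6,15-dihydroxy-1-oxo-6,7-secokaur-2-en-7,20-olide | CC1(C)C=CC(=O)[C@]2(COC(=O)[C@@]34C[C@@H](CC[C@@H]23)[C@]2(CO2)[C@H]4O)[C@@H]1CO | intermediate
40 | (5R,8S,9S,10S,13R,15S,16S)-16,17-epoxy-15-hydroxy-1,6-dioxo-6,7-secokaur-2-en-7,20-olide (CNP0537841.1) | CC1(C)C=CC(=O)[C@]2(COC(=O)[C@@]34C[C@@H](CC[C@@H]23)[C@]2(CO2)[C@H]4O)[C@@H]1C=O | target

Total step count: 27. Longest linear sequence: 27 steps (1 to 40; compounds 4, 8, 12, 25 and 28 are purchased).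

Steps most likely to fail

Step 25 (allylic oxidation). Hydrogen abstraction at C1 gives an allylic intermediate delocalised over C1–C3, so oxygen may be delivered to C3 with shift of the alkene (transposed enone), and the crowded C1 may react slowly enough for silyl ether cleavage to compete. Fallback, setting out from 37: allylic hydroxylation with SeO2 (0.5 equiv) and tBuOOH in CH2Cl2, an ene reaction followed by a [2,3]-sigmatropic shift that returns the alkene to C2=C3 and so places oxygen only at C1, should give the C1 allylic alcohol F5 (either C1 epimer serves); oxidation of this allylic alcohol with MnO2 then gives 38, where the route is rejoined.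

Step 21 (radical ring closure). The vinyl radical may take hydrogen from the stannane before it cyclises (simple loss of iodine), and the product enone may suffer conjugate reduction by the stannane. Fallback, setting out from 33: Luche reduction (NaBH4, CeCl3·7H2O, MeOH, −78 °C) first gives the 2-iodoallylic alcohol F3 as a mixture of C15 epimers; vinyl-radical 5-exo cyclisation of this classical substrate under the same stannane conditions gives the allylic alcohol F4, which is inert to the stannane; MnO2 oxidation of the epimer mixture converges on enone 34.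

Step 18 (Diels–Alder reaction). Cycloaddition at the neopentyl-type C9 may be sluggish, so that diene polymerisation competes, and at the temperature then needed the facial selectivity may erode. Fallback, setting out from 27: the far more reactive 2-(trimethylsilyloxy)buta-1,3-diene is used with ZnCl2 at −78 °C (the silyloxy-bearing carbon ends at C12, para to C8) to give the silyl enol ether adduct F1. CsF and N-phenylbis(trifluoromethanesulfonimide) convert it with retention of the C12=C13 position into the enol triflate F2. Reduction with Pd(OAc)2, PPh3, HCO2H and Bu3N in DMF then removes the triflate and returns to 29.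

Further compounds
F1 | step 18 | (1R,4′aS,6R,8′aS)-8′a-acetyl-6-({[tert-butyl(dimethyl)silyl]oxy}methyl)-5,5-dimethyl-6′-[(trimethylsilyl)oxy]-4′a,5′,8′,8′a-tetrahydrospiro[cyclohex-3-ene-1,4′-isochromen]-1′(3′H)-one | CC1(C)C=CC[C@]2(COC(=O)[C@@]3(C(C)=O)CC=C(O[Si](C)(C)C)C[C@@H]23)[C@@H]1CO[Si](C)(C)C(C)(C)C
F2 | step 18 | (1R,4′aS,6R,8′aS)-8′a-acetyl-6-({[tert-butyl(dimethyl)silyl]oxy}methyl)-5,5-dimethyl-1′-oxo-1′,3′,4′a,5′,8′,8′a-hexahydrospiro[cyclohex-3-ene-1,4′-isochromen]-6′-yl trifluoromethanesulfonate | CC1(C)C=CC[C@]2(COC(=O)[C@@]3(C(C)=O)CC=C(OS(=O)(=O)C(F)(F)F)C[C@@H]23)[C@@H]1CO[Si](C)(C)C(C)(C)C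
F3 | step 21 | (1R,4′aS,6R,8′aS)-6-({[tert-butyl(dimethyl)silyl]oxy}methyl)-8′a-[(1RS)-1-hydroxy-2-iodoprop-2-en-1-yl]-5,5-dimethyl-4′a,5′,8′,8′a-tetrahydrospiro[cyclohex-3-ene-1,4′-isochromen]-1′(3′H)-one | CC1(C)C=CC[C@]2(COC(=O)[C@@]3(C(O)C(I)=C)CC=CC[C@@H]23)[C@@H]1CO[Si](C)(C)C(C)(C)C
F4 | step 21 | (5R,8S,9S,10R,13R,15RS)-6-{[tert-butyl(dimethyl)silyl]oxy}-15-hydroxy-6,7-secokaura-2,16-dien-7,20-olide | CC1(C)C=CC[C@]2(COC(=O)[C@@]34C[C@@H](CC[C@@H]23)C(=C)C4O)[C@@H]1CO[Si](C)(C)C(C)(C)C
F5 | step 25 | (1RS,5R,8S,9S,10S,13R,15S,16S)-6-{[tert-butyl(dimethyl)silyl]oxy}-16,17-epoxy-1-hydroxy-15-[(triethylsilyl)oxy]-6,7-secokaur-2-en-7,20-olide | CC1(C)C=CC(O)[C@]2(COC(=O)[C@@]34C[C@@H](CC[C@@H]23)[C@]2(CO2)[C@H]4O[Si](CC)(CC)CC)[C@@H]1CO[Si](C)(C)C(C)(C)C
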